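**Assumption:** the allylborane 2 is defined by its structure (isopinocampheyl groups of the (−)-α-pinene series, "lIpc"), because sign labels for this reagent are not uniform.

## Retrosynthetic overview

1. Hansfordiol G ⇐ global acid deprotection of the bis-MOM / TBS ether 18.
2. Aryl–C1′ bond: B-alkyl Suzuki–Miyaura coupling of the 9-BBN adduct of diene 14 with aryl bromide 16.
3. C8′=C9′ (Z): Wittig reaction of aldehyde 10 with the oct-7-enyl ylide 13.
4. C9′–C13′: cross-metathesis of homoallylic silyl ether 5 with methyl pent-4-enoate, then hydrogenation and DIBAL-H.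
5. Key C14′–C15′ bond and the only stereocentre: asymmetric allylboration of propanal. The resorcinol ring is bought intact (5-bromoresorcinol), so no ring is formed.

## Route

**Step 1**
Reactants: 1 propanal; 2 allylbis[(1S,2R,3S,5S)-2,6,6-trimethylbicyclo[3.1.1]hept-3-yl]borane (lIpc2B-allyl)
Product: 4 (3S)-hex-5-en-3-ol, via diisopinocampheylborinate ester 3 (not isolated)
Conditions: 2 (1 M in pentane, 1.1 equiv), Et2O, −100 → −78 °C, 2 h; then 3 M NaOH, 30% H2O2, 0 → 40 °C; fractional distillation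
Reagents that add atoms: none
Why: Brown asymmetric allylboration (carbonyl allylation) through a closed chair Zimmerman–Traxler transition state, in which the lIpc ligands deliver allyl to the Re face of propanal and set C-3 as S (expected ≥94% ee under salt-free conditions at −100 °C).

**Step 2**
Reactants: 4 (3S)-hex-5-en-3-ol
Product: 5 tert-butyl{[(3S)-hex-5-en-3-yl]oxy}dimethylsilane
Conditions: TBSCl (1.2 equiv), imidazole (2.5 equiv), DMF, 0 °C → rt, 12 h
Reagents that add atoms: tert-butyldimethylsilyl chloride, CC(C)(C)[Si](C)(C)Cl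
Why: Corey silylation of an unhindered secondary alcohol at oxygen, so no bond to the stereocentre is touched.

**Step 3**
Reactants: 5 tert-butyl{[(3S)-hex-5-en-3-yl]oxy}dimethylsilane; 6 methyl pent-4-enoate (3 equiv)
Product: 7 methyl (4E,7S)-7-[(tert-butyldimethylsilyl)oxy]non-4-enoate (E major; the minor 4Z isomer is carried along)
Conditions: Grubbs second-generation catalyst (3 mol %), CH2Cl2, 40 °C, 12 h
Reagents that add atoms: none
Why: Olefin cross-metathesis of two terminal alkenes driven by loss of ethylene, with the cheap ester in excess to favour the cross product; the E/Z ratio is irrelevant because the alkene is hydrogenated next.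

**Step 4**
Reactants: 7 methyl (4E,7S)-7-[(tert-butyldimethylsilyl)oxy]non-4-enoate
Product: 8 methyl (7S)-7-[(tert-butyldimethylsilyl)oxy]nonanoate
Conditions: H2 (1 atm), 10% Pd/C, EtOAc, rt, 6 h
Reagents that add atoms: none
Why: Heterogeneous catalytic hydrogenation of a disubstituted alkene; the ester and the TBS ether are inert in EtOAc.

**Step 5**
Reactants: 8 methyl (7S)-7-[(tert-butyldimethylsilyl)oxy]nonanoate
Product: 10 (7S)-7-[(tert-butyldimethylsilyl)oxy]nonanal, via aluminium hemiacetal 9 (not isolated)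
Conditions: DIBAL-H (1.1 equiv, 1 M in hexanes), CH2Cl2, −78 °C, 1 h; MeOH, then aq. Rochelle salt, rt
Reagents that add atoms: none
Why: DIBAL-H partial reduction of a methyl ester, in which the tetrahedral aluminium hemiacetal persists at −78 °C and releases the aldehyde only on work-up.

**Step 6**
Reactants: 11 8-bromooct-1-ene
Product: 12 (oct-7-en-1-yl)triphenylphosphonium bromide
Conditions: PPh3 (1.05 equiv), MeCN, reflux, 36 h; trituration with Et2O
Reagents that add atoms: triphenylphosphine, c1ccc(cc1)P(c1ccccc1)c1ccccc1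
Why: SN2 quaternisation of triphenylphosphine by a primary alkyl bromide (phosphonium salt formation).

**Step 7**
Reactants: 12 (oct-7-en-1-yl)triphenylphosphonium bromide; 10 (7S)-7-[(tert-butyldimethylsilyl)oxy]nonanal
Product: 14 tert-butyl{[(3S,9Z)-heptadeca-9,16-dien-3-yl]oxy}dimethylsilane, via phosphonium ylide 13 (not isolated)
Conditions: 12 (1.3 equiv), NaHMDS (1.25 equiv), THF, 0 °C, 30 min; then 10, −78 °C → rt, 3 h
Reagents that add atoms: none
Why: Lithium-salt-free Wittig olefination of a non-stabilised ylide with an aliphatic aldehyde under kinetic control gives the Z-alkene (expected Z:E ≥95:5); the stereocentre is remote and untouched.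

**Step 8**
Reactants: 15 5-bromobenzene-1,3-diol
Product: 16 1-bromo-3,5-bis(methoxymethoxy)benzene
Conditions: MOMCl (2.6 equiv), i-Pr2NEt (3.0 equiv), CH2Cl2, 0 °C → rt, 12 h
Reagents that add atoms: chloromethyl methyl ether, COCCl
Why: O-alkylation of both phenols with the reactive α-chloro ether (MOM protection), giving acetals that survive the basic coupling and leave under mild acid.

**Step 9**
Reactants: 14 tert-butyl{[(3S,9Z)-heptadeca-9,16-dien-3-yl]oxy}dimethylsilane; 16 1-bromo-3,5-bis(methoxymethoxy)benzene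
Product: 18 tert-butyl{[(3S,9Z)-17-[3,5-bis(methoxymethoxy)phenyl]heptadec-9-en-3-yl]oxy}dimethylsilane, via B-alkyl-9-BBN borane 17 (not isolated)
Conditions: 9-BBN (0.5 M in THF, 1.15 equiv), 0 °C → rt, 4 h; then 16 (1.1 equiv), PdCl2(dppf) (5 mol %), 3 M aq. K3PO4 (3 equiv), DMF, 60 °C, 12 h
Reagents that add atoms: none
Why: 9-BBN hydroborates the terminal alkene anti-Markovnikov far faster than the internal Z-alkene, and B-alkyl Suzuki–Miyaura coupling then forms the sp3–sp2 bond without disturbing the Z-olefin or the silyl and MOM ethers.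

**Step 10**
Reactants: 18 tert-butyl{[(3S,9Z)-17-[3,5-bis(methoxymethoxy)phenyl]heptadec-9-en-3-yl]oxy}dimethylsilane
Product: 19 hansfordiol G, 5-[(8Z,15S)-15-hydroxyheptadec-8-en-1-yl]benzene-1,3-diol
Conditions: HCl (1.25 M in MeOH), 40 °C, 6 h
Reagents that add atoms: none
Why: Acid-catalysed solvolysis (acetal exchange of both MOM ethers and methanolysis of the Si–O bond) frees the three hydroxyls; the isolated Z-alkene is inert and the carbinol C–O bond is not broken, so the S configuration is retained.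

## Compound list

1 | propanal | CCC=O | starting material
2 | allylbis[(1S,2R,3S,5S)-2,6,6-trimethylbicyclo[3.1.1]hept-3-yl]borane (lIpc2B-allyl, from (−)-α-pinene) | C=CCB([C@H]1C[C@H]2C[C@@H]([C@@H]1C)C2(C)C)[C@H]1C[C@H]2C[C@@H]([C@@H]1C)C2(C)C | starting material
3 | (3S)-hex-5-en-3-yl diisopinocampheylborinate (lIpc series; not isolated) | CC[C@H](OB([C@H]1C[C@H]2C[C@@H]([C@@H]1C)C2(C)C)[C@H]1C[C@H]2C[C@@H]([C@@H]1C)C2(C)C)CC=C | intermediate
4 | (3S)-hex-5-en-3-ol | CC[C@H](O)CC=C | intermediate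
5 | tert-butyl{[(3S)-hex-5-en-3-yl]oxy}dimethylsilane | CC[C@H](O[Si](C)(C)C(C)(C)C)CC=C | intermediate
6 | methyl pent-4-enoate | C=CCCC(=O)OC | starting material
7 | methyl (4E,7S)-7-[(tert-butyldimethylsilyl)oxy]non-4-enoate (E major) | CC[C@H](O[Si](C)(C)C(C)(C)C)C/C=C/CCC(=O)OC | intermediate
8 | methyl (7S)-7-[(tert-butyldimethylsilyl)oxy]nonanoate | CC[C@H](O[Si](C)(C)C(C)(C)C)CCCCCC(=O)OC | intermediate
9 | diisobutylaluminium hemiacetal of 8 (not isolated; hemiacetal carbon unassigned) | CC[C@H](O[Si](C)(C)C(C)(C)C)CCCCCC(OC)O[Al](CC(C)C)CC(C)C | intermediate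
10 | (7S)-7-[(tert-butyldimethylsilyl)oxy]nonanal | CC[C@H](O[Si](C)(C)C(C)(C)C)CCCCCC=O | intermediate
11 | 8-bromooct-1-ene | C=CCCCCCCBr | starting material
12 | (oct-7-en-1-yl)triphenylphosphonium bromide | C=CCCCCCC[P+](c1ccccc1)(c1ccccc1)c1ccccc1.[Br-] | intermediate
13 | (oct-7-en-1-ylidene)triphenylphosphorane (not isolated) | C=CCCCCCC=P(c1ccccc1)(c1ccccc1)c1ccccc1 | intermediate
14 | tert-butyl{[(3S,9Z)-heptadeca-9,16-dien-3-yl]oxy}dimethylsilane | CC[C@H](O[Si](C)(C)C(C)(C)C)CCCCC/C=C\CCCCCC=C | intermediate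
15 | 5-bromobenzene-1,3-diol (5-bromoresorcinol) | Oc1cc(O)cc(Br)c1 | starting material
16 | 1-bromo-3,5-bis(methoxymethoxy)benzene | COCOc1cc(Br)cc(OCOC)c1 | intermediate
17 | 9-[(8Z,15S)-15-[(tert-butyldimethylsilyl)oxy]heptadec-8-en-1-yl]-9-borabicyclo[3.3.1]nonane (not isolated) | CC[C@H](O[Si](C)(C)C(C)(C)C)CCCCC/C=C\CCCCCCCB1C2CCCC1CCC2 | intermediate
18 | tert-butyl{[(3S,9Z)-17-[3,5-bis(methoxymethoxy)phenyl]heptadec-9-en-3-yl]oxy}dimethylsilane | CC[C@H](O[Si](C)(C)C(C)(C)C)CCCCC/C=C\CCCCCCCc1cc(OCOC)cc(OCOC)c1 | intermediate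
19 | hansfordiol G, 5-[(8Z,15S)-15-hydroxyheptadec-8-en-1-yl]benzene-1,3-diol | CC[C@H](O)CCCCC/C=C\CCCCCCCc1cc(O)cc(O)c1 | target

## Step count and risks

Total steps: 10. Longest linear sequence: 8 (steps 1, 2, 3, 4, 5, 7, 9, 10).

**Step 3 (cross-metathesis).** Both partners are terminal type-I olefins, so the product distribution is statistical, homodimerisation of 5 wastes chiral material, and Ru–H-induced double-bond migration can shorten the chain. The fallback sets out from 5 and returns at 10. Ozonolysis of 5 (O3, CH2Cl2, −78 °C) gives 3-[(2S)-2-[(tert-butyldimethylsilyl)oxy]butyl]-1,2,4-trioxolane F1, which PPh3 reduces to (3S)-3-[(tert-butyldimethylsilyl)oxy]pentanal F2. A Wittig reaction of F2 with the ylide from commercial [3-(ethoxycarbonyl)propyl]triphenylphosphonium bromide (NaHMDS, THF, −78 °C) gives ethyl (4Z,7S)-7-[(tert-butyldimethylsilyl)oxy]non-4-enoate F3. Hydrogenation (H2, Pd/C, EtOAc) gives ethyl (7S)-7-[(tert-butyldimethylsilyl)oxy]nonanoate F4, and DIBAL-H at −78 °C as in step 5 gives 10.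

**Step 7 (Wittig).** A few percent of the 9E isomer may form and cannot easily be removed later. The fallback sets out from 10 and returns at 18. Ohira–Bestmann homologation of 10 (dimethyl (1-diazo-2-oxopropyl)phosphonate, K2CO3, MeOH) gives tert-butyl{[(3S)-dec-9-yn-3-yl]oxy}dimethylsilane F5. Lithiation (n-BuLi, THF, −78 °C) and alkylation with 7-bromohept-1-ene (DMPU, rt) gives tert-butyl{[(3S)-heptadec-16-en-9-yn-3-yl]oxy}dimethylsilane F6. 9-BBN adds to the terminal alkene in preference to the internal alkyne to give 9-[(15S)-15-[(tert-butyldimethylsilyl)oxy]heptadec-8-yn-1-yl]-9-borabicyclo[3.3.1]nonane F7, which is coupled with 16 under the conditions of step 9 to give tert-butyl{[(3S)-17-[3,5-bis(methoxymethoxy)phenyl]heptadec-9-yn-3-yl]oxy}dimethylsilane F8. Lindlar semihydrogenation (Pd/CaCO3/Pb, quinoline, H2, EtOAc) of F8 gives 18 with the Z geometry fixed by syn addition.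

**Step 9 (hydroboration / B-alkyl Suzuki).** Oxidative addition to the electron-rich aryl bromide may be slow, the alkylborane may protodeboronate or undergo β-hydride elimination, and excess 9-BBN could touch the internal alkene. The fallback sets out from 16 (and uses aldehyde 10) and returns at 18; it forms the aryl–chain bond before the olefin. Sonogashira coupling of 16 with oct-7-yn-1-ol (Pd(PPh3)2Cl2, CuI, Et3N, 70 °C) gives 8-[3,5-bis(methoxymethoxy)phenyl]oct-7-yn-1-ol F9. Hydrogenation (H2, Pd/C, EtOAc) gives 8-[3,5-bis(methoxymethoxy)phenyl]octan-1-ol F10. Appel bromination (CBr4, PPh3, CH2Cl2, 0 °C) gives 1-(8-bromooctyl)-3,5-bis(methoxymethoxy)benzene F11, and PPh3 in MeCN at reflux gives {8-[3,5-bis(methoxymethoxy)phenyl]octyl}triphenylphosphonium bromide F12. NaHMDS in THF converts F12 into {8-[3,5-bis(methoxymethoxy)phenyl]octylidene}triphenylphosphorane F13, which reacts with 10 at −78 °C → rt to give 18.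

## Further compounds

F1 | step 3 | 3-[(2S)-2-[(tert-butyldimethylsilyl)oxy]butyl]-1,2,4-trioxolane | CC[C@H](O[Si](C)(C)C(C)(C)C)CC1OCOO1
F2 | step 3 | (3S)-3-[(tert-butyldimethylsilyl)oxy]pentanal | CC[C@H](O[Si](C)(C)C(C)(C)C)CC=O
F3 | step 3 | ethyl (4Z,7S)-7-[(tert-butyldimethylsilyl)oxy]non-4-enoate | CC[C@H](O[Si](C)(C)C(C)(C)C)C/C=C\CCC(=O)OCC
F4 | step 3 | ethyl (7S)-7-[(tert-butyldimethylsilyl)oxy]nonanoate | CC[C@H](O[Si](C)(C)C(C)(C)C)CCCCCC(=O)OCC
F5 | step 7 | tert-butyl{[(3S)-dec-9-yn-3-yl]oxy}dimethylsilane | CC[C@H](O[Si](C)(C)C(C)(C)C)CCCCCC#C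
F6 | step 7 | tert-butyl{[(3S)-heptadec-16-en-9-yn-3-yl]oxy}dimethylsilane | CC[C@H](O[Si](C)(C)C(C)(C)C)CCCCCC#CCCCCCC=C
F7 | step 7 | 9-[(15S)-15-[(tert-butyldimethylsilyl)oxy]heptadec-8-yn-1-yl]-9-borabicyclo[3.3.1]nonane | CC[C@H](O[Si](C)(C)C(C)(C)C)CCCCCC#CCCCCCCCB1C2CCCC1CCC2
F8 | step 7 | tert-butyl{[(3S)-17-[3,5-bis(methoxymethoxy)phenyl]heptadec-9-yn-3-yl]oxy}dimethylsilane | CC[C@H](O[Si](C)(C)C(C)(C)C)CCCCCC#CCCCCCCCc1cc(OCOC)cc(OCOC)c1
F9 | step 9 | 8-[3,5-bis(methoxymethoxy)phenyl]oct-7-yn-1-ol | OCCCCCCC#Cc1cc(OCOC)cc(OCOC)c1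
F10 | step 9 | 8-[3,5-bis(methoxymethoxy)phenyl]octan-1-ol | OCCCCCCCCc1cc(OCOC)cc(OCOC)c1
F11 | step 9 | 1-(8-bromooctyl)-3,5-bis(methoxymethoxy)benzene | BrCCCCCCCCc1cc(OCOC)cc(OCOC)c1
F12 | step 9 | {8-[3,5-bis(methoxymethoxy)phenyl]octyl}triphenylphosphonium bromide | COCOc1cc(CCCCCCCC[P+](c2ccccc2)(c2ccccc2)c2ccccc2)cc(OCOC)c1.[Br-]
F13 | step 9 | {8-[3,5-bis(methoxymethoxy)phenyl]octylidene}triphenylphosphorane | COCOc1cc(CCCCCCCC=P(c2ccccc2)(c2ccccc2)c2ccccc2)cc(OCOC)c1
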